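**Retrosynthetic overview**
- Target ⇒ 5'-prenyl-4'-hydroxy isoflavone: the pyran ring is closed last by DDQ dehydrogenation (o-quinone methide, oxa-6π), as in chromene biosynthesis.
- Prenylphenol ⇒ 5'-bromo isoflavone + prenylstannane (Stille coupling, standing in for the aromatic prenyl transfer).
- Isoflavone ⇒ flavanone by oxidative 2,3-aryl shift with PhI(OH)OTs (isoflavone-synthase-type); this is the key step.
- Flavanone ⇒ 2,4-dihydroxyacetophenone + 5-bromovanillin: aldol condensation, then oxa-Michael closure in the same flask (chalcone → flavanone).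
- Ring order: ring C (flavanone) → aryl shift → prenyl → pyran ring.

Assumption: the target SMILES has no stereocentre, so the compound is achiral and is made as such; the racemic flavanone intermediates lose their only centre in step 3.

**Route**

Step 1
Reactants: 1 2,4-dihydroxyacetophenone; 2 5-bromovanillin (3-bromo-4-hydroxy-5-methoxybenzaldehyde)
Product: 4 (±)-2-(3-bromo-4-hydroxy-5-methoxyphenyl)-7-hydroxychroman-4-one, via (E)-2'-hydroxychalcone 3 (not isolated)
Conditions: HCl(g)-saturated EtOH, 0 °C → rt, 24 h; then reflux, 24 h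
Reagents that add atoms: none
Why: Acid-catalysed Claisen–Schmidt aldol condensation gives the 2'-hydroxychalcone, whose phenol then closes ring C by 6-endo oxa-Michael addition to the protonated enone (chalcone synthase/chalcone isomerase sequence in one flask); acid is used because three free phenols shut down the base-mediated aldol, and C-2 forms as a racemate that is erased in step 3.

Step 2
Reactants: 4 (±)-2-(3-bromo-4-hydroxy-5-methoxyphenyl)-7-hydroxychroman-4-one
Product: 5 (±)-2-[3-bromo-5-methoxy-4-(triisopropylsilyloxy)phenyl]-7-(triisopropylsilyloxy)chroman-4-one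
Conditions: TIPSCl (2.6 equiv), imidazole (5 equiv), DMF, 40 °C, 12 h
Reagents that add atoms: triisopropylsilyl chloride, CC(C)[Si](Cl)(C(C)C)C(C)C
Why: Silyl ether formation masks both phenols against the trivalent iodine oxidant of step 3, aryl TIPS ethers being stable to the sulfonic acid released there and keeping the 4'-oxygen a donor, while imidazole is too weak a base to reopen the flavanone.

Step 3
Reactants: 5 (±)-2-[3-bromo-5-methoxy-4-(triisopropylsilyloxy)phenyl]-7-(triisopropylsilyloxy)chroman-4-one
Product: 6 3-[3-bromo-5-methoxy-4-(triisopropylsilyloxy)phenyl]-7-(triisopropylsilyloxy)-4H-chromen-4-one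
Conditions: PhI(OH)OTs (1.2 equiv), TsOH·H2O (10 mol %), HC(OMe)3, rt → 45 °C, 8 h; aq. NaHCO3
Reagents that add atoms: none
Why: Oxidative 2,3-aryl migration of a flavanone with a hypervalent iodine reagent (laboratory counterpart of isoflavone synthase): the electrophilic iodine attacks C-3 of the acid-enolised ketone, the C-2 aryl shifts to C-3 as iodobenzene leaves while O-1 stabilises the C-2 cation, and proton loss gives the chromone and removes the only stereocentre.

Step 4
Reactants: 6 3-[3-bromo-5-methoxy-4-(triisopropylsilyloxy)phenyl]-7-(triisopropylsilyloxy)-4H-chromen-4-one; 7 tributyl(3-methylbut-2-en-1-yl)stannane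
Product: 9 7-hydroxy-3-[4-hydroxy-3-methoxy-5-(3-methylbut-2-en-1-yl)phenyl]-4H-chromen-4-one, via bis-TIPS prenyl isoflavone 8 (not isolated)
Conditions: Pd(PPh3)4 (8 mol %), DMF, 100 °C, 8 h; then Bu4NF/AcOH (1:1, 3 equiv), THF, 0 °C → rt
Reagents that add atoms: none
Why: Stille cross-coupling at zerovalent palladium places the prenyl group on the brominated carbon (reductive elimination at the unhindered primary allyl terminus gives the linear isomer), and buffered fluoride then cleaves both aryl silyl ethers without touching the chromone or the trisubstituted alkene.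

Step 5
Reactants: 9 7-hydroxy-3-[4-hydroxy-3-methoxy-5-(3-methylbut-2-en-1-yl)phenyl]-4H-chromen-4-one
Product: 10 7-hydroxy-3-(8-methoxy-2,2-dimethyl-2H-chromen-6-yl)-4H-chromen-4-one
Conditions: DDQ (1.1 equiv), 1,4-dioxane, 80 °C, 1 h
Reagents that add atoms: none
Why: DDQ dehydrogenative cyclisation: hydride abstraction from the benzylic–allylic CH2 of the electron-rich o-prenylphenol gives an o-quinone methide that closes by oxa-6π electrocyclisation to the 2,2-dimethyl-2H-chromene, as in chromene biosynthesis, while the electron-poor ring A phenol has no such C–H and is left alone.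

**Compound list**

1 | 2,4-dihydroxyacetophenone | CC(=O)c1ccc(O)cc1O | starting material
2 | 5-bromovanillin (3-bromo-4-hydroxy-5-methoxybenzaldehyde) | COc1cc(C=O)cc(Br)c1O | starting material
3 | (E)-3-(3-bromo-4-hydroxy-5-methoxyphenyl)-1-(2,4-dihydroxyphenyl)prop-2-en-1-one | O=C(/C=C/c1cc(OC)c(O)c(Br)c1)c1ccc(O)cc1O | intermediate (not isolated)
4 | (±)-2-(3-bromo-4-hydroxy-5-methoxyphenyl)-7-hydroxychroman-4-one (racemate) | COc1cc(C2CC(=O)c3ccc(O)cc3O2)cc(Br)c1O | intermediate
5 | (±)-2-[3-bromo-5-methoxy-4-(triisopropylsilyloxy)phenyl]-7-(triisopropylsilyloxy)chroman-4-one (racemate) | COc1cc(C2CC(=O)c3ccc(O[Si](C(C)C)(C(C)C)C(C)C)cc3O2)cc(Br)c1O[Si](C(C)C)(C(C)C)C(C)C | intermediate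
6 | 3-[3-bromo-5-methoxy-4-(triisopropylsilyloxy)phenyl]-7-(triisopropylsilyloxy)-4H-chromen-4-one | COc1cc(-c2coc3cc(O[Si](C(C)C)(C(C)C)C(C)C)ccc3c2=O)cc(Br)c1O[Si](C(C)C)(C(C)C)C(C)C | intermediate
7 | tributyl(3-methylbut-2-en-1-yl)stannane | CCCC[Sn](CCCC)(CCCC)CC=C(C)C | starting material
8 | 3-[3-methoxy-5-(3-methylbut-2-en-1-yl)-4-(triisopropylsilyloxy)phenyl]-7-(triisopropylsilyloxy)-4H-chromen-4-one | COc1cc(-c2coc3cc(O[Si](C(C)C)(C(C)C)C(C)C)ccc3c2=O)cc(CC=C(C)C)c1O[Si](C(C)C)(C(C)C)C(C)C | intermediate (not isolated)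
9 | 7-hydroxy-3-[4-hydroxy-3-methoxy-5-(3-methylbut-2-en-1-yl)phenyl]-4H-chromen-4-one | COc1cc(-c2coc3cc(O)ccc3c2=O)cc(CC=C(C)C)c1O | intermediate
10 | 7-hydroxy-3-(8-methoxy-2,2-dimethyl-2H-chromen-6-yl)-4H-chromen-4-one (achiral) | COc1cc(-c2coc3cc(O)ccc3c2=O)cc2c1OC(C)(C)C=C2 | target

**Step count**

Total steps: 5. Longest linear sequence: 5 (1 + 2 → 4 → 5 → 6 → 9 → 10).

**Steps most likely to fail, with fallbacks**

Step 3 is the most exposed. The migrating aryl carries bromine and a doubly flanked silyloxy group, so it is only a moderate migrator, and 2,3-dehydrogenation to the flavone or 3-methoxylation may compete. The fallback moves the aryl shift to the open-chain chalcone, before ring C exists. It sets out from chalcone 3, filtered off when step 1 is stopped before the reflux. NaH and MeOCH2Cl in DMF give (E)-1-[2,4-bis(methoxymethoxy)phenyl]-3-[3-bromo-5-methoxy-4-(methoxymethoxy)phenyl]prop-2-en-1-one F1. Tl(NO3)3·3H2O (trivalent thallium) in MeOH/HC(OMe)3 at rt then effects methoxythallation of the enone and 1,2-aryl shift to the racemic acetal 1-[2,4-bis(methoxymethoxy)phenyl]-2-[3-bromo-5-methoxy-4-(methoxymethoxy)phenyl]-3,3-dimethoxypropan-1-one F2. 3 M HCl in MeOH at 60 °C removes the three MOM groups and closes ring C with loss of methanol to 3-(3-bromo-4-hydroxy-5-methoxyphenyl)-7-hydroxy-4H-chromen-4-one F3. TIPSCl and imidazole in DMF bring this back to the route at 6.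

Step 4 is next. The prenylstannane can couple through its tertiary terminus (reverse prenyl) or be lost by protodestannylation, and oxidative addition next to the bulky silyloxy group is slow. The fallback splits the prenyl transfer into allylation and olefin metathesis. It sets out from 6: allyltributylstannane with Pd(PPh3)4 in DMF at 100 °C gives 3-[3-allyl-5-methoxy-4-(triisopropylsilyloxy)phenyl]-7-(triisopropylsilyloxy)-4H-chromen-4-one F4, with no regiochemical ambiguity. Cross-metathesis with excess 2-methylbut-2-ene using the second-generation Grubbs catalyst, RuCl2(=CHPh)(H2IMes)(PCy3), in CH2Cl2 at 40 °C converts the allyl into the prenyl group. This comes back to the route at 8, which is desilylated as in step 4.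

Step 1 is third. The hydroxy aldehyde is a poor electrophile and the chalcone–flavanone equilibrium is incomplete; unreacted 3 can be recycled, but the yield may stay low. The fallback condenses protected partners under base and lets acid do deprotection and ring closure together. It sets out from 1 and 2: MeOCH2Cl and K2CO3 in acetone give 1-[2-hydroxy-4-(methoxymethoxy)phenyl]ethanone F5 (the chelated 2-OH stays free) and 3-bromo-5-methoxy-4-(methoxymethoxy)benzaldehyde F6. KOH in EtOH at rt (Claisen–Schmidt) joins them to (E)-3-[3-bromo-5-methoxy-4-(methoxymethoxy)phenyl]-1-[2-hydroxy-4-(methoxymethoxy)phenyl]prop-2-en-1-one F7. 3 M HCl in MeOH at reflux removes both MOM groups and closes ring C by oxa-Michael addition, coming back to the route at 4.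

**Further compounds**

F1 | step 3 | (E)-1-[2,4-bis(methoxymethoxy)phenyl]-3-[3-bromo-5-methoxy-4-(methoxymethoxy)phenyl]prop-2-en-1-one | COCOc1ccc(C(=O)/C=C/c2cc(OC)c(OCOC)c(Br)c2)c(OCOC)c1
F2 | step 3 | (±)-1-[2,4-bis(methoxymethoxy)phenyl]-2-[3-bromo-5-methoxy-4-(methoxymethoxy)phenyl]-3,3-dimethoxypropan-1-one | COCOc1ccc(C(=O)C(C(OC)OC)c2cc(OC)c(OCOC)c(Br)c2)c(OCOC)c1
F3 | step 3 | 3-(3-bromo-4-hydroxy-5-methoxyphenyl)-7-hydroxy-4H-chromen-4-one | COc1cc(-c2coc3cc(O)ccc3c2=O)cc(Br)c1O
F4 | step 4 | 3-[3-allyl-5-methoxy-4-(triisopropylsilyloxy)phenyl]-7-(triisopropylsilyloxy)-4H-chromen-4-one | C=CCc1cc(-c2coc3cc(O[Si](C(C)C)(C(C)C)C(C)C)ccc3c2=O)cc(OC)c1O[Si](C(C)C)(C(C)C)C(C)C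
F5 | step 1 | 1-[2-hydroxy-4-(methoxymethoxy)phenyl]ethanone | CC(=O)c1ccc(OCOC)cc1O
F6 | step 1 | 3-bromo-5-methoxy-4-(methoxymethoxy)benzaldehyde | COCOc1c(Br)cc(C=O)cc1OC
F7 | step 1 | (E)-3-[3-bromo-5-methoxy-4-(methoxymethoxy)phenyl]-1-[2-hydroxy-4-(methoxymethoxy)phenyl]prop-2-en-1-one | COCOc1ccc(C(=O)/C=C/c2cc(OC)c(OCOC)c(Br)c2)c(O)c1
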